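Its constants come from no measurement; no experiment stands behind them.

The constant with which L takes J, 2100 /M/s, is twice the one with which Q takes Z, 1000 /M/s, but L has to be made during the run while Q stands there from the start, so I expected the charge of Q to turn the lead from J.L to Q.Z.

| flask | J | Q | time |
|---|---|---|---|
| summer | 1.0 mM | 0.950 equiv | 3.0 s |
| autumn | 1.0 mM | 1.90 equiv | 3.0 s |
| dawn | 1.0 mM | 3.80 equiv | 3.0 s |

    J + Q ⇌ Z + L (K1 = 0.64, k1 = 480 /M/s)
    Q + Z → Q.Z (k2 = 1000 /M/s)
    J + L → J.L (k3 = 2100 /M/s)

* which of these there is most of at the end, counted by the J in it, summer (Q.Z / Z / J / J.L)
* which of these there is most of at the end, counted by the J in it, autumn (Q.Z / Z / J / J.L)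
* which of these there is most of at the end, counted by the J in it, dawn (Q.Z / Z / J / J.L)
* the largest of these amounts at the end, in percent of the J charged, summer
* the largest of these amounts at the end, in percent of the J charged, autumn
* the largest of these amounts at the end, in percent of the J charged, dawn

I asked how far each constant could move the outcome, and I asked it of dawn, where the half-life of J by the forward first step, 0.380 s, is far shorter than the run of 3.0 s; in summer the same half-life, 1.5 s, fits into the run just twice, so I made no figure for summer or autumn. At dawn I assumed, as a rough first pass, that Z goes straight on to Q.Z, and I left the Z standing out of the count, although k2 is just twice k1. J then leaves by a route to Q.Z at k1·c(Q) and a route to J.L at k3·c(L), and c(L) is what Q.Z has gained over J.L. I call the split number k3 times the J charged, divided by k1·c(Q), and with Q as charged it is 1.15. Writing u and v for the shares of J in Q.Z and J.L, their difference is one minus exp(−a·u), divided by the split number a, and u and v together make up the charge.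

Starting from u of 0.5 gave 69.0%. Putting back the mean Q this implies raised a to 1.41 and u to 72.1%, with c(L) at 0.442 mM. K1 and k2 enter as the reversal of Z against its capture, a share of 0.106; adding it to a moved u just to 71.7%, and an error of that size in k3 or k1 would do the same.

The forecast, stepping the equations by hand and holding at dawn that “Z is trapped quickly”, named J.L at 32% in summer, Q.Z at 49% in autumn and Q.Z at 70.5% at dawn, a dawn figure lower than my 71.7%.

The simulation gave J.L at 32.4% in summer, Q.Z at 49.6% in autumn and Q.Z at 69.6% at dawn. Dawn's Q ended at 63% of its charge, a mean that gives a of 1.41, and c(L) stood at 0.405 mM against my 0.442 mM. With 2.30 equiv of Q in the dawn flask, a starts at 1.90 and reaches 2.67 on the second pass, giving J.L of 34.5%; that flask held 35.5% of J.L, with 4.02% of J and 4.11% of Z still standing.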